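- A gap of 3.5 percentage points separates the X readings at 25.0 min between the violet run, charged with 22 mM, and the green run, charged with 110 mM. This gap is the first sign that the flasks asked about, charged from 20 mM to 100 mM, do not simply scale.

| flask | X | remark | time |
|---|---|---|---|
| violet | 22 mM | run made earlier |  |
| green | 110 mM | run made earlier |  |
| north-east | 20 mM |  | 25 min |
| north-west | 30 mM |  | 25 min |
| south-west | 50 mM |  | 25 min |
| north | 60 mM |  | 25 min |
| west | 100 mM |  | 25 min |

| run | time / min | G / % | X / % |
|---|---|---|---|
| violet | 2.00 | 0 | 87.0 |
| violet | 4.00 | 0.6 | 75.7 |
| violet | 8.00 | 3.4 | 56.2 |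
| violet | 12.0 | 6.8 | 42.1 |
| violet | 25.0 | 15.9 | 15.1 |
| green | 2.00 | 0 | 86.0 |
| green | 4.00 | 2.6 | 72.4 |
| green | 8.00 | 4.2 | 55.6 |
| green | 12.0 | 7.0 | 38.6 |
| green | 25.0 | 17.4 | 11.6 |

(readings scatter by 1 percentage point)

- the numbers in the tables scatter by 1 percentage point (one standard deviation)
- a reading or a percentage of G counts all its forms, free or not
- the concentration of G that is asked is that of its free form alone
- "hardly changes" means that all values lie within two and a half points (for a concentration: within two and a half percent of the largest)
- a reading of X is of its free form alone

- [G] (only what is free in solution) at the end for north-east, north-west, south-west, north, west, in this order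
- the shape of the row from first to last (falls, then rises / rises, then falls / hardly changes / falls all the way / rises all the way)

- The bench rule says that first-order percent curves do not depend on the charge, so a percent reading times the charge gives a concentration. The mean G reading of 16.6% then puts west at 16.6 mM.
- The rule stops where the two runs part by more than their scatter. The gap is 2.47 times the scatter of a difference of two readings, and at 12.0 min the gap is again 3.5 points, with the same sign.
- An X reading counts free X, while a G reading counts every form of G, so a pair of X with G hides X and still stays inside the G reading.
- The quantity to watch is the partner concentration, the free X in mM at the end. It is 12.8 mM in green, above the 3.32 mM in violet, and the share of G held in pairs grows with it.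
- My own reckoning takes the gap as G held in pairs in green. That leaves 13.9% free, so west comes to about 13.9 mM, and the row still rises, but more slowly than the charge.
- The forecast gives 3.3 mM, 5 mM, 8.3 mM, 10 mM and 16.6 mM, so it rises all the way, on the ground that “Nothing in the data shows G being sequestered”. At west it stands above my reckoning.
- The flask gives 2.34 mM, 3.34 mM, 5.10 mM, 5.90 mM and 8.67 mM, and the row rises all the way.

    X → E (k = 0.0410 /min)
    X → Z (k = 0.0280 /min)
    Z → L (k = 0.0740 /min)
    L ⇌ G (K = 0.680, k = 0.290 /min)
    G ⇌ E (K = 1.20, k = 0.0300 /min)
    X + L → D (k = 0.770 /M/min)
    L → J (k = 0.00440 /min)
    X + G ⇌ Q, settled at all times (K = 79.0 /M)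

- With pairing constant 79 /M, the free share of G (its free fraction) is one over one plus that constant times the partner concentration. At 12.8 mM this gives 49.7%. West ends near that, with 13.1 mM of free X, so its G of 17.7%, pairs counted, gives 8.80 mM beside 8.67 mM. North-east, with 3.29 mM of free X, gives 2.34 mM beside 2.34 mM. Part of the 2.34 mM of north-east comes by way of Z and L together: with the reaction of X to Z taken away the flask ends at 1.22 mM, and with the reaction of Z to L taken away at 1.10 mM.

The earlier runs and the new flask were generated by integration on assumed constants, noise included.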